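**Strategy.** Numbering the chain C1 (OCH2) to C9 and the ring C10 (CH), C11 (C=CH2), C12–C14, C15 (CMe2), the plan rests on cutting both C7–C8 and C7–CH3 at the E alkene C6=C7, whose substituents (methyl and C8 on C7, the C5–C4 arm on C6) are those of a ring-opened 2,3-dihydrofuran. In one flask the (S)-iodide made of ring C10–C15 and its CH2CH2I arm, lithiated dihydrofuran and iodomethane are joined on copper: a stereospecific 1,2-metalate shift forms C7–C8 and opens the heterocycle, and methylation forms C7–CH3. The precursor is a primary iodide with one remote stereocentre and an exocyclic alkene; the C4 alcohol released then carries the last prenyl unit and the malonate.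

Key step: step 9

Assumption: in step 6 whichever enantiomer of 1-phenylethylamine forms the less soluble salt with the (S)-acid is taken.

Step 1
Reactants: 1 3-methylcyclohex-2-en-1-one
Product: 3 3,3-dimethylcyclohex-1-en-1-yl trifluoromethanesulfonate, via lithium enolate 2 (not isolated)
Conditions: Me2CuLi (MeLi, CuI), Et2O, 0 °C; then PhNTf2, THF, 0 → 20 °C; aq NH4Cl
Reagents that add atoms: lithium dimethylcuprate, `[Li+].C[Cu-]C`; N-phenylbis(trifluoromethanesulfonimide), `O=S(=O)(N(c1ccccc1)S(=O)(=O)C(F)(F)F)C(F)(F)F`
Why: Cuprate conjugate addition builds the gem-dimethyl carbon and leaves the enolate double bond fixed toward that carbon, so O-sulfonylation of the enolate (enolate trapping) should give the enol triflate as one regioisomer.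

Step 2
Reactants: 3 3,3-dimethylcyclohex-1-en-1-yl trifluoromethanesulfonate
Product: 4 methyl 3,3-dimethylcyclohex-1-ene-1-carboxylate
Conditions: CO (1 atm), MeOH, Pd(OAc)2 (3 mol %), PPh3 (6 mol %), Et3N, DMF, 20 → 50 °C
Reagents that add atoms: carbon monoxide, `[C-]#[O+]`; methanol, `CO`
Why: Palladium-catalysed methoxycarbonylation of an enol triflate (oxidative addition to zerovalent palladium, CO insertion, methanolysis of the acylpalladium) should give the conjugated ester with the double bond unmoved.

Step 3
Reactants: 4 methyl 3,3-dimethylcyclohex-1-ene-1-carboxylate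
Product: 5 (3,3-dimethylcyclohex-1-en-1-yl)methanol
Conditions: i-Bu2AlH (2.3 equiv), CH2Cl2, −78 → 0 °C; aq KNaC4H4O6 (potassium sodium tartrate)
Reagents that add atoms: none
Why: 1,2-Hydride reduction of the conjugated ester by i-Bu2AlH should stop at the allylic alcohol, since the aluminium hydride does not add to the alkene.

Step 4
Reactants: 5 (3,3-dimethylcyclohex-1-en-1-yl)methanol; 6 triethyl orthoacetate
Product: 8 rac-ethyl 2-(2,2-dimethyl-6-methylidenecyclohexyl)acetate, via mixed ketene acetal 7 (not isolated)
Conditions: 6 (6 equiv), EtCO2H (5 mol %), 140 °C, EtOH distilled off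
Reagents that add atoms: none
Why: Johnson–Claisen rearrangement, in which acid-catalysed exchange gives ketene acetal 7 and its [3,3]-sigmatropic shift forms the ring C–CH2CO2Et bond beside the quaternary carbon while moving the double bond to the exocyclic position; the new stereocentre is formed as a racemate.

Step 5
Reactants: 8 rac-ethyl 2-(2,2-dimethyl-6-methylidenecyclohexyl)acetate
Product: 9 rac-2-(2,2-dimethyl-6-methylidenecyclohexyl)acetic acid
Conditions: LiOH, THF–MeOH–H2O, 50 °C; then 1 M HCl, 0 °C, to pH 3
Reagents that add atoms: lithium hydroxide, `[Li+].[OH-]`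
Why: Saponification of a primary acetate ester, in which hydroxide does not touch the alkene and the cold, brief acidification should spare the exocyclic double bond.

Step 6
Reactants: 9 rac-2-(2,2-dimethyl-6-methylidenecyclohexyl)acetic acid; 10 1-phenylethylamine (the enantiomer that crystallises with the (S)-acid)
Product: 11 1-phenylethylammonium 2-[(1S)-2,2-dimethyl-6-methylidenecyclohexyl]acetate
Conditions: 10 (0.55 equiv), acetone, reflux → 4 °C; recrystallised to constant rotation
Reagents that add atoms: none
Why: Classical resolution by diastereomeric salt formation, in which the two salts differ in solubility so that fractional crystallisation should enrich the salt of the (S)-acid, its purity to be checked by chiral GC of the derived methyl ester.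

Step 7
Reactants: 11 1-phenylethylammonium 2-[(1S)-2,2-dimethyl-6-methylidenecyclohexyl]acetate
Product: 13 2-[(1S)-2,2-dimethyl-6-methylidenecyclohexyl]ethan-1-ol, via free (S)-acid 12 (not isolated)
Conditions: 1 M HCl, Et2O, 0 °C; organic layer dried (MgSO4); then LiAlH4, Et2O, 0 → 20 °C; H2O, aq NaOH
Reagents that add atoms: none
Why: Acidification frees the carboxylic acid and hydride reduction with LiAlH4 takes it to the primary alcohol, leaving the isolated 1,1-disubstituted alkene and the non-acidic ring stereocentre untouched.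

Step 8
Reactants: 13 2-[(1S)-2,2-dimethyl-6-methylidenecyclohexyl]ethan-1-ol
Product: 14 (2S)-2-(2-iodoethyl)-1,1-dimethyl-3-methylidenecyclohexane
Conditions: I2, PPh3, imidazole, CH2Cl2, 0 → 20 °C
Reagents that add atoms: iodine, `II`
Why: Appel-type iodination, in which iodide displaces the alkoxyphosphonium group by SN2 at the primary carbon under imidazole-buffered conditions that should spare the acid-sensitive exocyclic alkene.

Step 9
Reactants: 14 (2S)-2-(2-iodoethyl)-1,1-dimethyl-3-methylidenecyclohexane; 15 2,3-dihydrofuran; 16 iodomethane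
Product: 21 (3E)-6-[(1S)-2,2-dimethyl-6-methylidenecyclohexyl]-4-methylhex-3-en-1-ol, via primary alkyllithium 17 (not isolated), via 5-lithio-2,3-dihydrofuran 18 (not isolated), via mixed lithium cuprate 19 (not isolated), via alkenylcopper alkoxide 20 (not isolated)
Conditions: 14, t-BuLi (2.05 equiv), Et2O–pentane, −78 °C; CuBr·SMe2 (1.0 equiv), Me2S–Et2O, −78 → −50 °C; 18 (from 15, t-BuLi, THF, −78 → 0 °C), −78 → 20 °C; MeI (excess), DMPU, 0 → 20 °C; aq NH4Cl–NH3
Reagents that add atoms: none
Why: Iodine–lithium exchange gives alkyllithium 17, which with CuBr·SMe2 and 18 forms mixed cuprate 19; on warming, the alkyl group shifts from copper to the oxygen-bearing alkenyl carbon anti to the breaking C–O bond (inversion at that carbon), so C7–C8 forms and the heterocycle opens to alkenylcopper 20 with copper cis to the oxidoethyl arm. Iodomethane then alkylates the C–Cu bond with retention and forms C7–CH3. The closest known reaction type is the 1,2-metalate rearrangement of cuprates of α-lithiated cyclic enol ethers followed by electrophilic trapping, which gives trisubstituted homoallylic alcohols. No ring is closed and no stereocentre is created; the only stereochemical element set is the C6=C7 geometry, which the inversion-then-retention sequence fixes as E. The selectivity needed is transfer of the primary alkyl group in preference to its loss by β-hydride elimination, which low temperature and prompt conversion of the alkylcopper into the cuprate should secure, while C10 is remote and non-acidic and keeps its S configuration.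

Step 10
Reactants: 21 (3E)-6-[(1S)-2,2-dimethyl-6-methylidenecyclohexyl]-4-methylhex-3-en-1-ol
Product: 22 (2S)-2-[(3E)-6-bromo-3-methylhex-3-en-1-yl]-1,1-dimethyl-3-methylidenecyclohexane
Conditions: CBr4, PPh3, CH2Cl2, 0 °C
Reagents that add atoms: tetrabromomethane, `BrC(Br)(Br)Br`
Why: Appel bromination, an SN2 displacement of the alkoxyphosphonium group by bromide at the primary carbon under neutral conditions, so neither alkene should migrate; the bromide is chosen over the iodide because it inserts magnesium with less Wurtz coupling.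

Step 11
Reactants: 22 (2S)-2-[(3E)-6-bromo-3-methylhex-3-en-1-yl]-1,1-dimethyl-3-methylidenecyclohexane; 23 ethyl but-2-ynoate
Product: 27 ethyl (2E,6E)-9-[(1S)-2,2-dimethyl-6-methylidenecyclohexyl]-3,7-dimethylnona-2,6-dienoate, via Grignard reagent 24 (not isolated), via alkylcopper 25 (not isolated), via alkenylcopper adduct 26 (not isolated)
Conditions: Mg, THF, 20 → 40 °C; CuBr·SMe2 (1.0 equiv), THF, −78 → −40 °C; 23 (1.5 equiv), −78 °C; MeOH then aq NH4Cl, −78 → 20 °C
Reagents that add atoms: none
Why: Grignard formation, transmetalation to the alkylcopper and syn carbocupration of the ynoate place the alkyl group on the methyl-bearing alkyne carbon and copper cis to it on the α-carbon, and protonation at −78 °C with retention should give the E-enoate.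

Step 12
Reactants: 27 ethyl (2E,6E)-9-[(1S)-2,2-dimethyl-6-methylidenecyclohexyl]-3,7-dimethylnona-2,6-dienoate
Product: 28 (2E,6E)-9-[(1S)-2,2-dimethyl-6-methylidenecyclohexyl]-3,7-dimethylnona-2,6-dien-1-ol
Conditions: i-Bu2AlH (2.3 equiv), CH2Cl2, −78 °C; aq KNaC4H4O6 (potassium sodium tartrate)
Reagents that add atoms: none
Why: 1,2-Hydride reduction of the conjugated ester by i-Bu2AlH should give the allylic alcohol without touching any of the three alkenes or their geometry.

Step 13
Reactants: 28 (2E,6E)-9-[(1S)-2,2-dimethyl-6-methylidenecyclohexyl]-3,7-dimethylnona-2,6-dien-1-ol; 29 2,2-dimethyl-1,3-dioxane-4,6-dione (Meldrum's acid)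
Product: 30 3-{[(2E,6E)-9-[(1S)-2,2-dimethyl-6-methylidenecyclohexyl]-3,7-dimethylnona-2,6-dien-1-yl]oxy}-3-oxopropanoic acid
Conditions: 29 (1.2 equiv), toluene, 85 °C
Reagents that add atoms: none
Why: Alcoholysis of Meldrum's acid, in which the alcohol opens the activated cyclic diester and loss of acetone leaves the hydrogen malonate directly, without coupling agent or protecting group and below the temperature of decarboxylation.

**Compound list**

1 | 3-methylcyclohex-2-en-1-one | `CC1=CC(=O)CCC1` | starting material
2 | lithium 3,3-dimethylcyclohex-1-en-1-olate | `[Li+].[O-]C1=CC(C)(C)CCC1` | intermediate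
3 | 3,3-dimethylcyclohex-1-en-1-yl trifluoromethanesulfonate | `FC(F)(F)S(=O)(=O)OC1=CC(C)(C)CCC1` | intermediate
4 | methyl 3,3-dimethylcyclohex-1-ene-1-carboxylate | `COC(=O)C1=CC(C)(C)CCC1` | intermediate
5 | (3,3-dimethylcyclohex-1-en-1-yl)methanol | `OCC1=CC(C)(C)CCC1` | intermediate
6 | triethyl orthoacetate | `CCOC(C)(OCC)OCC` | starting material
7 | 1-{[(1-ethoxyethenyl)oxy]methyl}-3,3-dimethylcyclohex-1-ene | `C=C(OCC)OCC1=CC(C)(C)CCC1` | intermediate
8 | rac-ethyl 2-(2,2-dimethyl-6-methylidenecyclohexyl)acetate | `C=C1CCCC(C)(C)C1CC(=O)OCC` | intermediate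
9 | rac-2-(2,2-dimethyl-6-methylidenecyclohexyl)acetic acid | `C=C1CCCC(C)(C)C1CC(=O)O` | intermediate
10 | 1-phenylethylamine (one enantiomer, drawn here and in 11 without its configuration) | `CC(N)c1ccccc1` | starting material
11 | 1-phenylethylammonium 2-[(1S)-2,2-dimethyl-6-methylidenecyclohexyl]acetate | `C=C1CCCC(C)(C)[C@@H]1CC(=O)[O-].CC([NH3+])c1ccccc1` | intermediate
12 | 2-[(1S)-2,2-dimethyl-6-methylidenecyclohexyl]acetic acid | `C=C1CCCC(C)(C)[C@@H]1CC(=O)O` | intermediate
13 | 2-[(1S)-2,2-dimethyl-6-methylidenecyclohexyl]ethan-1-ol | `C=C1CCCC(C)(C)[C@@H]1CCO` | intermediate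
14 | (2S)-2-(2-iodoethyl)-1,1-dimethyl-3-methylidenecyclohexane | `C=C1CCCC(C)(C)[C@@H]1CCI` | intermediate
15 | 2,3-dihydrofuran | `C1=COCC1` | starting material
16 | iodomethane | `CI` | starting material
17 | {2-[(1S)-2,2-dimethyl-6-methylidenecyclohexyl]ethyl}lithium | `C=C1CCCC(C)(C)[C@@H]1CC[Li]` | intermediate
18 | 5-lithio-2,3-dihydrofuran | `[Li]C1=CCCO1` | intermediate
19 | lithium {2-[(1S)-2,2-dimethyl-6-methylidenecyclohexyl]ethyl}(4,5-dihydrofuran-2-yl)cuprate | `[Li+].C=C1CCCC(C)(C)[C@@H]1CC[Cu-]C2=CCCO2` | intermediate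
20 | lithium (3Z)-4-cuprio-6-[(1S)-2,2-dimethyl-6-methylidenecyclohexyl]hex-3-en-1-olate (copper cis to the oxidoethyl arm) | `[Li+].C=C1CCCC(C)(C)[C@@H]1CC/C([Cu])=C/CC[O-]` | intermediate
21 | (3E)-6-[(1S)-2,2-dimethyl-6-methylidenecyclohexyl]-4-methylhex-3-en-1-ol | `C=C1CCCC(C)(C)[C@@H]1CC/C(C)=C/CCO` | intermediate
22 | (2S)-2-[(3E)-6-bromo-3-methylhex-3-en-1-yl]-1,1-dimethyl-3-methylidenecyclohexane | `C=C1CCCC(C)(C)[C@@H]1CC/C(C)=C/CCBr` | intermediate
23 | ethyl but-2-ynoate | `CC#CC(=O)OCC` | starting material
24 | {(3E)-6-[(1S)-2,2-dimethyl-6-methylidenecyclohexyl]-4-methylhex-3-en-1-yl}magnesium bromide | `C=C1CCCC(C)(C)[C@@H]1CC/C(C)=C/CC[Mg]Br` | intermediate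
25 | {(3E)-6-[(1S)-2,2-dimethyl-6-methylidenecyclohexyl]-4-methylhex-3-en-1-yl}copper (as its MgBr2 complex) | `C=C1CCCC(C)(C)[C@@H]1CC/C(C)=C/CC[Cu]` | intermediate
26 | ethyl (2Z,6E)-2-cuprio-9-[(1S)-2,2-dimethyl-6-methylidenecyclohexyl]-3,7-dimethylnona-2,6-dienoate (copper cis to C4) | `C=C1CCCC(C)(C)[C@@H]1CC/C(C)=C/CC/C(C)=C(/C(=O)OCC)[Cu]` | intermediate
27 | ethyl (2E,6E)-9-[(1S)-2,2-dimethyl-6-methylidenecyclohexyl]-3,7-dimethylnona-2,6-dienoate | `C=C1CCCC(C)(C)[C@@H]1CC/C(C)=C/CC/C(C)=C/C(=O)OCC` | intermediate
28 | (2E,6E)-9-[(1S)-2,2-dimethyl-6-methylidenecyclohexyl]-3,7-dimethylnona-2,6-dien-1-ol | `C=C1CCCC(C)(C)[C@@H]1CC/C(C)=C/CC/C(C)=C/CO` | intermediate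
29 | 2,2-dimethyl-1,3-dioxane-4,6-dione (Meldrum's acid) | `CC1(C)OC(=O)CC(=O)O1` | starting material
30 | 3-{[(2E,6E)-9-[(1S)-2,2-dimethyl-6-methylidenecyclohexyl]-3,7-dimethylnona-2,6-dien-1-yl]oxy}-3-oxopropanoic acid | `C=C1CCCC(C)(C)[C@@H]1CC/C(C)=C/CC/C(C)=C/COC(=O)CC(=O)O` | target

**Total step count:** 13.
**Longest linear sequence:** 13 steps (1 → 30); compounds 6, 10, 15, 16, 23 and 29 are purchased and enter directly.

**Three steps most likely to fail**

Step 9. The alkylcopper or the mixed cuprate may decay by β-hydride elimination or homocoupling faster than the alkyl group migrates, or the alkenylcopper may be protonated before it is methylated, so the alkyl fragment is lost or the methyl is missing. The fallback sets out from 14 and returns at 21. Lithiated dihydrofuran 18 (from 15 and t-BuLi) is alkylated with iodide 14 in THF–DMPU (−30 → 20 °C) to give (S)-5-{2-[2,2-dimethyl-6-methylidenecyclohexyl]ethyl}-2,3-dihydrofuran F1. F1 is then opened with MeMgBr and catalytic NiCl2(PPh3)2 in refluxing toluene. This nickel-catalysed Grignard coupling of the enol-ether C–O bond runs with retention, so methyl ends up cis to the hydroxyethyl arm and the product is 21.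

Step 6. The two diastereomeric salts may co-crystallise or fail to crystallise, so enrichment stalls short of a single enantiomer. The fallback sets out from 9 and returns at 13, replacing steps 6 and 7. Acid 9 is activated as its mixed pivalic anhydride (PivCl, Et3N, THF) and used to acylate (S)-4-benzyloxazolidin-2-one in the presence of LiCl. This gives (4S)-4-benzyl-3-{2-[(1S)-2,2-dimethyl-6-methylidenecyclohexyl]acetyl}oxazolidin-2-one F2 and its diastereomer (4S)-4-benzyl-3-{2-[(1R)-2,2-dimethyl-6-methylidenecyclohexyl]acetyl}oxazolidin-2-one F3, which are separated by chromatography. LiBH4 (Et2O, one equivalent of H2O, 0 °C) then reduces F2 directly to alcohol 13 and releases the auxiliary.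

Step 11. The alkenylcopper adduct may equilibrate through its allenoate form if the mixture warms before the quench, eroding the C2=C3 geometry, and Wurtz coupling may consume bromide during magnesium insertion. The fallback sets out from 22 and returns at 27. Grignard reagent 24, made from 22 as before, is cross-coupled under Fe(acac)3 catalysis (THF–NMP, −30 °C) with ethyl (2E)-3-{[(trifluoromethyl)sulfonyl]oxy}but-2-enoate F4, which is prepared from ethyl acetoacetate with Tf2O and aqueous Me4NOH. The coupling replaces the triflate with retention at a preformed alkene of defined geometry and should give 27.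

**Further compounds**

F1 | step 9 | (S)-5-{2-[2,2-dimethyl-6-methylidenecyclohexyl]ethyl}-2,3-dihydrofuran | `C=C1CCCC(C)(C)[C@@H]1CCC2=CCCO2`
F2 | step 6 | (4S)-4-benzyl-3-{2-[(1S)-2,2-dimethyl-6-methylidenecyclohexyl]acetyl}oxazolidin-2-one | `C=C1CCCC(C)(C)[C@@H]1CC(=O)N2[C@@H](Cc3ccccc3)COC2=O`
F3 | step 6 | (4S)-4-benzyl-3-{2-[(1R)-2,2-dimethyl-6-methylidenecyclohexyl]acetyl}oxazolidin-2-one | `C=C1CCCC(C)(C)[C@H]1CC(=O)N2[C@@H](Cc3ccccc3)COC2=O`
F4 | step 11 | ethyl (2E)-3-{[(trifluoromethyl)sulfonyl]oxy}but-2-enoate | `CCOC(=O)/C=C(C)/OS(=O)(=O)C(F)(F)F`
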